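**Assumptions and conventions (remarks on the chemistry)**

- Ring A is numbered a1 (acyl carbon), a2 (OH next to the methyl), a3 (methyl), a4 (methoxy), a5 (CH2 bridge), a6 (OH). Ring B carries chromanone numbering. RA stands for the 2,4-bis(benzyloxy)-6-methoxy-5-methyl-3-[(2R)-2-methylbutanoyl]benzyl group, that is ring A with its CH2.
- Benzyl alkynyl ethers are assumed to undergo a [3,3] sigmatropic shift (to an arylketene and then an indan-2-one) near 60 °C, which is below the temperature a 3-alkoxycyclobutenone needs to open. The ring B alkyne is therefore methoxyethyne, C5 is carried as a methyl ether, and the last step is a chelation-directed Lewis acid deprotection. The benzyl ynol ether 17 is used only at or below room temperature.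
- A malonate homologation would end in a hot alkaline ester hydrolysis next to the enolisable stereocenter. It is replaced by a buffered one-pot Meldrum's acid/formate sequence.
- Neither ynol ether is assumed to be purchasable; both are made (steps 6 and 8).

## Structural features

The target joins two hexasubstituted, phloroglucinol-derived benzene rings through a single CH2 group. Ring A is an acylphloroglucinol monomethyl ether: the (2R)-2-methylbutanoyl group on a1 is flanked by free hydroxyls on a2 and a6, a3 carries a methyl, a4 a methoxy group para to the ketone, and a5 the bridge. Ring B is the benzene ring of a 2,2-dimethylchroman-4-one, with hydroxyls on C5 and C7, a methyl on C6, the bridge on C8, the ring oxygen O1 on C8a and the ketone carbon C4 on C4a. The only stereocenter is the carbon alpha to the ring A ketone; it has no stereogenic neighbour, but it is enolisable and can be lost without any change in constitution. Fragile points are the diarylmethane link between two very electron-rich rings (acid-induced scission, base-induced scrambling once the phenols are free), the 5-hydroxychromanone (ring opening and reclosure onto the C5 oxygen), and the a4 methyl ether, which must outlast the unmasking of four phenols. The real difficulty is regiochemical: the three oxygens of ring B are almost equivalent, yet only the one on C8a, next to the bridge carbon C8, may become O1, and in ring A only the a4 oxygen may be methylated. The key step exploits the fact that ring B needs exactly one free hydroxyl (C8a) beside exactly one unsubstituted carbon (C4a), with the C5 and C7 oxygens masked: a cyclobutenone/alkoxyalkyne benzannulation writes this pattern directly, the ketene carbonyl becoming C8a–OH and the alkyne CH becoming C4a.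

## Logic of the disconnections

**33 back to 32.** The O–CH2Ph bonds at a2, a6 and C7 and the O–CH3 bond at C5 are cut. All four phenols stay masked to the end because free phenols on both sides of the bridge make it labile. The gain is a set of non-polar, stable intermediates. The demand is one operation that removes three benzyl ethers and the carbonyl-chelated C5 methyl ether, spares the a4 methyl ether and does not enolise the ketone.

**32 back to 28 and 29.** C4–C4a and O1–C2 are cut. The cut is placed here because 28 has a single free hydroxyl (C8a) beside a single free ring carbon (C4a), so only one pyranone can form. The gain is removal of the whole heterocycle in one operation from a commodity acid. The demand is a C-acylation mild enough for the CH2 bridge and the stereocenter.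

**28 back to 20 and 23 (key).** C4a–C8a, C5–C6 and C8–C8a are cut, which takes ring B apart. These are the bonds a vinylketene/alkyne annulation makes, and the annulation puts the only free hydroxyl on C8a. The gain is that ring B shrinks to a four-membered ring and a two-carbon alkyne, and the regiochemical problem becomes a choice of which partner carries which substituent. The demand is that both partners survive the temperature of the ring opening; 23 has no β-hydrogen and no benzylic O-substituent, so it has no retro-ene or sigmatropic exit.

**20 back to 12 and 17.** C1–C2 and C3–C4 of the four-membered ring are cut (ketene plus ynol ether). This sets the 2-methyl, 3-benzyloxy, 4-arylmethyl pattern through alkyne polarisation. The gain is a plain carboxylic acid and a three-carbon ynol ether. The demand is ketene generation under mild base, with 17 kept cold.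

**17 back to 13 and 14; 23 back to 21.** In 17 the O–C(sp) bond and the C(sp)–CH3 bond are cut; 23 comes from 21 by two eliminations. Both are short preparations from bulk chemicals. The demand is low temperature and prompt use.

**12 back to 8 and 9.** The C–C bond between the bridge carbon and the future C8 is cut (condensation, reduction, decarboxylation). A two-carbon homologation of an aldehyde avoids a benzylic halide and strong base. The gain is a stable aldehyde precursor. The demand is reduction of the alkylidene malonate only, with the aryl ketone untouched.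

**8 back to 7, and 7 back to 5.** The two O–benzyl bonds and the a5–CHO bond are cut. Formylation is easiest on the free phenol, where a5 is the only unsubstituted carbon. The demand is exhaustive O-benzylation of two chelated phenols without C-alkylation.

**5 back to 4.** The a4 O–CH3 bond is cut. The hydroxyl para to the ketone is the only one not hydrogen-bonded to it. The demand is clean mono-methylation.

**4 back to 1 and 2 (through 3).** The a1–C(=O) bond is cut. The two free positions of 1 are equivalent by symmetry and the stereocenter is bought. The demand is acylation without loss of configuration.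

## Other disconnections considered

**Alternative 1:** The cut is C8–C8a and C4a–C5 of ring B, with the pyranone kept intact. In the forward step the bis(silyloxy)diene A1, carrying a ring A without its acyl group, adds through its terminus to C6 of bromopyranone A2 (Mukaiyama–Michael, forming C8–C8a). The resulting enolate closes on the ester-level carbon (forming C4a–C5) with loss of the methoxy group, and loss of HBr aromatises to A3.

- In its favour: O1 is part of A2 from the start, so the question of which ring B oxygen closes the pyranone never arises and no acylation of a finished diarylmethane ring B is needed. On this point it is better than the chosen plan. The stereocenter would also be introduced late and carried through fewer steps, again better.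
- Against it here: A2 is a vinylogous ester and a weak acceptor, attacked at its oxygen-bearing carbon by a diene whose reacting termini are both fully substituted. The closing step must bond to a carbon that already carries bromine. A3 still lacks the acyl group, so 3 would have to be introduced by a Friedel–Crafts reaction on a molecule with two free ring B phenols and an acid-sensitive bridge, with no later chance to upgrade enantiomeric purity.
- Comparison: on structure the two plans are equal, since both fix the ring B pattern unambiguously. On mechanism the chosen plan relies on a pericyclic cascade whose ring-closing step is intramolecular and tolerant of crowding, whereas this one needs two polar bond formations at hindered centres. Step economy is about equal: the chromanone closure is saved, but the preparation of A1 and A2 and a late acylation are added.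

**Alternative 2:** The cut is a2–a3 and a1–a6 of ring A. In the forward step the ketene-acetal diene A4, which carries the complete chromanone, adds to the chiral alkoxy-ynone A5, and loss of methoxytrimethylsilane aromatises to A6.

- In its favour: this is the most convergent plan. The acyl group and its stereocenter arrive in one piece, and ring A is born with its three oxygens differentiated (free a6 hydroxyl, a2 benzyl ether, a4 methyl ether), so no selective methylation is needed. On convergence and on ring A oxygen differentiation it is better than the chosen plan.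
- Against it here: the chromanone in A4 must first be made regiochemically pure by classical closure, so the ring B problem is moved and not solved. The ketene acetal of A4 must be generated beside the enolisable C3 methylene of the chromanone. A5 is a benzyl alkynyl ether with its stereocenter alpha to an ynone carbonyl, which is thermally and configurationally more exposed than the ketone in the chosen plan. Both new bonds form intermolecularly between fully substituted carbons.
- Comparison: structurally it is better for ring A and worse for ring B. Mechanistically its regiochemistry rests on a push-pull alkyne whose electrophilic carbon is deactivated by its own oxygen, against the clean ynol ether polarisation of the chosen plan. Step economy would be equal or slightly better only if the chromanone were in hand.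

**Alternative 3:** The cut is a5–a6 and a3–a4 of ring A, with a1–a6 re-formed in the electrocyclisation. In the forward step cyclobutenone A7 and the chromanone-bearing 1-methoxyalkyne A8 are heated to give phenol A9.

- In its favour: it is the same reaction family as the chosen plan, so mechanistically equal. A7 has an unsubstituted C4 and is the simplest member of its class, and A8 is a methyl alkynyl ether and thermally robust, so the thermal step is arguably easier than in the chosen plan. Ring A again emerges with differentiated oxygens.
- Against it here: ring A is the easy ring, available from 1 in a few classical steps thanks to symmetry, so the annulation is spent where it is least needed. The ring B pyranone regiochemistry is left to a classical closure. A9 has a free a1 position, so 3 must be introduced last by a Friedel–Crafts reaction on the finished diarylmethane. A8 requires an alkynylation in the presence of the C4 ketone.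
- Comparison: mechanism is equal. On structure it is inferior, because the harder ring is not addressed. Step economy is similar or slightly worse.

Key step: step 9

## Route

Step 1
Reactants: 1 2-methylbenzene-1,3,5-triol; 2 (2R)-2-methylbutanoic acid
Product: 4 (2R)-2-methyl-1-(2,4,6-trihydroxy-3-methylphenyl)butan-1-one, via (2R)-2-methylbutanoyl chloride 3 (not isolated)
Conditions: 2, (COCl)2, DMF (cat.), CH2Cl2, 0 °C → rt; then 1, AlCl3, PhNO2/CH2Cl2, 0 °C → rt; aq. HCl
Reagents that add atoms: none
Why: Friedel–Crafts C-acylation of a phloroglucinol; the two free positions of 1 are equivalent by symmetry and the first acyl group deactivates the ring against a second. The stereocenter comes from 2; the acid chloride is made without base and the acylation is run cold so that neither ketene formation nor enolisation of the aluminium-chelated ketone should erode it (enantiomeric purity to be assayed on 4).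

Step 2
Reactants: 4 (2R)-2-methyl-1-(2,4,6-trihydroxy-3-methylphenyl)butan-1-one
Product: 5 (2R)-1-(2,6-dihydroxy-4-methoxy-3-methylphenyl)-2-methylbutan-1-one
Conditions: Me2SO4 (1.05 equiv), K2CO3 (1.1 equiv), acetone, rt → 40 °C
Reagents that add atoms: dimethyl sulfate, COS(=O)(=O)OC
Why: Williamson ether synthesis; the hydroxyl para to the acyl group is the most acidic and the only one not locked in a hydrogen bond to the ketone, so one equivalent of base and electrophile should methylate it selectively.

Step 3
Reactants: 5 (2R)-1-(2,6-dihydroxy-4-methoxy-3-methylphenyl)-2-methylbutan-1-one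
Product: 7 2,4-dihydroxy-6-methoxy-5-methyl-3-[(2R)-2-methylbutanoyl]benzaldehyde, via aryl iminium chloride 6 (not isolated)
Conditions: POCl3, DMF, EtOAc, 0 °C → rt; then H2O, 50 °C
Reagents that add atoms: N,N-dimethylformamide, CN(C)C=O; water, O
Why: Vilsmeier–Haack formylation at the single unsubstituted ring carbon, which is activated by an ortho hydroxyl, an ortho methoxy and a para hydroxyl; the iminium salt 6 is hydrolysed on aqueous work-up.

Step 4
Reactants: 7 2,4-dihydroxy-6-methoxy-5-methyl-3-[(2R)-2-methylbutanoyl]benzaldehyde
Product: 8 2,4-bis(benzyloxy)-6-methoxy-5-methyl-3-[(2R)-2-methylbutanoyl]benzaldehyde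
Conditions: BnBr (2.6 equiv), K2CO3, n-Bu4NI (cat.), DMF, 60 °C
Reagents that add atoms: benzyl bromide, BrCc1ccccc1
Why: Williamson benzylation of both chelated phenols under forcing but weakly basic conditions; carbonate is far too weak to deprotonate the ketone alpha carbon, and the polar aprotic medium favours O- over C-alkylation of the fully substituted ring.

Step 5
Reactants: 8 2,4-bis(benzyloxy)-6-methoxy-5-methyl-3-[(2R)-2-methylbutanoyl]benzaldehyde; 9 2,2-dimethyl-1,3-dioxane-4,6-dione (Meldrum's acid)
Product: 12 3-{2,4-bis(benzyloxy)-6-methoxy-5-methyl-3-[(2R)-2-methylbutanoyl]phenyl}propanoic acid, via arylidene Meldrum's acid 10 (not isolated), via arylmethyl Meldrum's acid 11 (not isolated)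
Conditions: HCO2H/Et3N (5:2), 50 °C, then 95–100 °C
Reagents that add atoms: water, O
Why: Tandem Knoevenagel condensation, conjugate reduction of the alkylidene malonate 10 by formate, and hydrolysis with decarboxylation of 11 in one pot. The medium is buffered and contains no strong base, and formate does not reduce the hindered aryl ketone, so the stereocenter and the benzyl ethers should pass unchanged.

Step 6
Reactants: 13 benzyl alcohol; 14 trichloroethylene
Product: 17 benzyl prop-1-yn-1-yl ether, via benzyl (E)-1,2-dichlorovinyl ether 15 (not isolated), via lithium (benzyloxy)ethynide 16 (not isolated)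
Conditions: KH, THF, 0 °C; 14, −50 °C → rt; n-BuLi (2.2 equiv), −78 → −40 °C; MeI, DMPU, −78 → 10 °C
Reagents that add atoms: iodomethane, CI
Why: Trichloroethylene route to ynol ethers: the alkoxide adds to dichloroacetylene formed in situ to give 15, two equivalents of n-BuLi effect elimination and chlorine–lithium exchange to 16, and C-methylation follows. Everything is kept at or below room temperature because of the thermal lability of benzyl alkynyl ethers.

Step 7
Reactants: 12 3-{2,4-bis(benzyloxy)-6-methoxy-5-methyl-3-[(2R)-2-methylbutanoyl]phenyl}propanoic acid; 17 benzyl prop-1-yn-1-yl ether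
Product: 20 3-(benzyloxy)-2-methyl-4-RA-cyclobut-2-en-1-one (both C4 epimers), via acid chloride 18 (not isolated), via ketene 19 (not isolated)
Conditions: (COCl)2, DMF (cat.), CH2Cl2, 0 °C → rt; concentrate; slow addition to 17 (2.5 equiv), Et3N (1.5 equiv), CH2Cl2, 0 °C → rt
Reagents that add atoms: none
Why: Dehydrochlorination of 18 gives aldoketene 19, which undergoes [2+2] cycloaddition with the electron-rich alkyne. The nucleophilic methyl-bearing alkyne carbon bonds to the ketene carbonyl carbon, which fixes the 2-methyl, 3-benzyloxy, 4-arylmethyl pattern. The new C4 stereocenter forms unselectively and is irrelevant because C4 becomes the aromatic C8.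

Step 8
Reactants: 21 2-chloro-1,1-dimethoxyethane
Product: 23 methoxyethyne, via sodium methoxyethynide 22 (not isolated)
Conditions: NaNH2 (3 equiv), liq. NH3, −33 °C; aq. NaCl, −20 °C; distil into cold toluene
Reagents that add atoms: none
Why: Base-induced loss of methanol and hydrogen chloride gives the sodium acetylide 22, which is protonated on quenching; a long-established preparation. The product (bp about 23 °C) is kept as a cold toluene solution.

Step 9
Reactants: 20 3-(benzyloxy)-2-methyl-4-RA-cyclobut-2-en-1-one; 23 methoxyethyne
Product: 28 3-(benzyloxy)-5-methoxy-4-methyl-2-RA-phenol, via vinylketene 24 (not isolated), via 4-vinylcyclobutenone 25 (not isolated), via dienylketene 26 (not isolated), via cyclohexadienone 27 (not isolated)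
Conditions: 23 (4 equiv), toluene, BHT (cat.), sealed tube, 90 → 125 °C
Reagents that add atoms: none
Why: The closest known reaction type is the Danheiser benzannulation of a cyclobutenone with an alkoxyacetylene. Thermal four-electron conrotatory opening of 20 cleaves C1–C4, with the arylmethyl group turning outward, and gives vinylketene 24; its ketene C=C bond adds to 23 in a [2+2] sense, the unsubstituted nucleophilic alkyne carbon bonding to the ketene carbonyl carbon (future C4a–C8a) and the methoxy-bearing carbon to the methyl-bearing carbon (future C5–C6), to give 25. A second four-electron opening of 25 leads to dienylketene 26, and ring B is closed by a thermally allowed six-electron disrotatory electrocyclisation that re-forms the old C1–C4 bond as C8–C8a; tautomerisation of 27 gives 28. No stereocenter is created: the C4 epimers of 20 converge on the same aromatic ring, and the (R) centre of the side chain is not touched by a neutral thermal process. The regioselectivity needed is secured by the polarisation of the ynol ether, whose β-carbon is the nucleophile, so the ketene oxygen ends as the single free hydroxyl on C8a beside the single CH at C4a. The chemoselectivity needed is survival of the alkyne at 90–125 °C: 23 has no β-hydrogen for a retro-ene loss of ketene and no benzyl group for a [3,3] shift, which is why it is used in place of a benzyl ethynyl ether. Ring A is inert because it has no free ring position and its ketone is shielded by two ortho benzyloxy groups.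

Step 10
Reactants: 28 3-(benzyloxy)-5-methoxy-4-methyl-2-RA-phenol; 29 3-methylbut-2-enoic acid
Product: 32 7-(benzyloxy)-5-methoxy-2,2,6-trimethyl-8-RA-chroman-4-one, via mixed anhydride 30 (not isolated), via hydroxyaryl enone 31 (not isolated)
Conditions: 29 (1.3 equiv), (CF3CO)2O (2.5 equiv), CH2Cl2, 0 °C → rt; evaporate; K2CO3 (0.3 equiv), MeOH, 0 °C → rt
Reagents that add atoms: none
Why: Friedel–Crafts acylation by the mixed trifluoroacetic anhydride 30 at C4a, the only unsubstituted carbon of ring B (ortho to the hydroxyl and the methoxy, para to the benzyloxy group), followed by 6-endo oxa-Michael addition of the C8a hydroxyl to enone 31 under mild base. Because C5 carries a methyl ether, only the C8a oxygen can close the pyranone, and the acylium-type electrophile favours acylation over tertiary-cation alkylation.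

Step 11
Reactants: 32 7-(benzyloxy)-5-methoxy-2,2,6-trimethyl-8-RA-chroman-4-one
Product: 33 5,7-dihydroxy-8-{2,4-dihydroxy-6-methoxy-5-methyl-3-[(2R)-2-methylbutanoyl]benzyl}-2,2,6-trimethylchroman-4-one
Conditions: BCl3 (8 equiv), C6HMe5 (6 equiv), CH2Cl2, −78 → −10 °C; H2O quench at −78 °C
Reagents that add atoms: none
Why: Lewis acid ether cleavage: BCl3 removes the three benzyl ethers (pentamethylbenzene traps the benzyl cations) and, through a boron chelate with the C4 carbonyl, the peri methyl ether on C5. The a4 methyl ether has no carbonyl neighbour and should survive at low temperature, and the absence of base excludes enolisation of the stereocenter and retro-oxa-Michael opening.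

## Compound list

1 | 2-methylbenzene-1,3,5-triol (2-methylphloroglucinol) | Cc1c(O)cc(O)cc1O | starting material
2 | (2R)-2-methylbutanoic acid | CC[C@@H](C)C(=O)O | starting material
3 | (2R)-2-methylbutanoyl chloride | CC[C@@H](C)C(=O)Cl | intermediate
4 | (2R)-2-methyl-1-(2,4,6-trihydroxy-3-methylphenyl)butan-1-one | CC[C@@H](C)C(=O)c1c(O)c(C)c(O)cc1O | intermediate
5 | (2R)-1-(2,6-dihydroxy-4-methoxy-3-methylphenyl)-2-methylbutan-1-one | CC[C@@H](C)C(=O)c1c(O)c(C)c(OC)cc1O | intermediate
6 | N-{2,4-dihydroxy-6-methoxy-5-methyl-3-[(2R)-2-methylbutanoyl]benzylidene}-N-methylmethanaminium chloride | C[N+](C)=Cc1c(O)c(C(=O)[C@H](C)CC)c(O)c(C)c1OC.[Cl-] | intermediate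
7 | 2,4-dihydroxy-6-methoxy-5-methyl-3-[(2R)-2-methylbutanoyl]benzaldehyde | O=Cc1c(O)c(C(=O)[C@H](C)CC)c(O)c(C)c1OC | intermediate
8 | 2,4-bis(benzyloxy)-6-methoxy-5-methyl-3-[(2R)-2-methylbutanoyl]benzaldehyde | O=Cc1c(OCc2ccccc2)c(C(=O)[C@H](C)CC)c(OCc2ccccc2)c(C)c1OC | intermediate
9 | 2,2-dimethyl-1,3-dioxane-4,6-dione (Meldrum's acid) | CC1(C)OC(=O)CC(=O)O1 | starting material
10 | 5-{2,4-bis(benzyloxy)-6-methoxy-5-methyl-3-[(2R)-2-methylbutanoyl]benzylidene}-2,2-dimethyl-1,3-dioxane-4,6-dione | CC1(C)OC(=O)C(=Cc2c(OCc3ccccc3)c(C(=O)[C@H](C)CC)c(OCc3ccccc3)c(C)c2OC)C(=O)O1 | intermediate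
11 | 5-RA-2,2-dimethyl-1,3-dioxane-4,6-dione | CC1(C)OC(=O)C(Cc2c(OCc3ccccc3)c(C(=O)[C@H](C)CC)c(OCc3ccccc3)c(C)c2OC)C(=O)O1 | intermediate
12 | 3-{2,4-bis(benzyloxy)-6-methoxy-5-methyl-3-[(2R)-2-methylbutanoyl]phenyl}propanoic acid | OC(=O)CCc1c(OCc2ccccc2)c(C(=O)[C@H](C)CC)c(OCc2ccccc2)c(C)c1OC | intermediate
13 | benzyl alcohol | OCc1ccccc1 | starting material
14 | trichloroethylene | ClC=C(Cl)Cl | starting material
15 | benzyl (E)-1,2-dichlorovinyl ether | Cl/C=C(/Cl)OCc1ccccc1 | intermediate
16 | lithium (benzyloxy)ethynide | [Li]C#COCc1ccccc1 | intermediate
17 | benzyl prop-1-yn-1-yl ether | CC#COCc1ccccc1 | intermediate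
18 | 3-{2,4-bis(benzyloxy)-6-methoxy-5-methyl-3-[(2R)-2-methylbutanoyl]phenyl}propanoyl chloride | ClC(=O)CCc1c(OCc2ccccc2)c(C(=O)[C@H](C)CC)c(OCc2ccccc2)c(C)c1OC | intermediate
19 | RA-ketene (3-aryl-prop-1-en-1-one) | O=C=CCc1c(OCc2ccccc2)c(C(=O)[C@H](C)CC)c(OCc2ccccc2)c(C)c1OC | intermediate
20 | 3-(benzyloxy)-2-methyl-4-RA-cyclobut-2-en-1-one (both C4 epimers) | O=C1C(Cc2c(OCc3ccccc3)c(C(=O)[C@H](C)CC)c(OCc3ccccc3)c(C)c2OC)C(OCc2ccccc2)=C1C | intermediate
21 | 2-chloro-1,1-dimethoxyethane | COC(CCl)OC | starting material
22 | sodium methoxyethynide | [Na]C#COC | intermediate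
23 | methoxyethyne | C#COC | intermediate
24 | (3Z)-3-(benzyloxy)-2-methyl-4-RA-buta-1,3-dien-1-one (vinylketene) | O=C=C(C)/C(OCc1ccccc1)=C/Cc1c(OCc2ccccc2)c(C(=O)[C@H](C)CC)c(OCc2ccccc2)c(C)c1OC | intermediate
25 | 4-[(1Z)-1-(benzyloxy)-2-RA-ethenyl]-3-methoxy-4-methylcyclobut-2-en-1-one (both epimers at the quaternary carbon) | O=C1C=C(OC)C1(C)/C(OCc1ccccc1)=C/Cc1c(OCc2ccccc2)c(C(=O)[C@H](C)CC)c(OCc2ccccc2)c(C)c1OC | intermediate
26 | (3E,5Z)-5-(benzyloxy)-3-methoxy-4-methyl-6-RA-hexa-1,3,5-trien-1-one (dienylketene) | O=C=C/C(OC)=C(C)\C(OCc1ccccc1)=C\Cc1c(OCc2ccccc2)c(C(=O)[C@H](C)CC)c(OCc2ccccc2)c(C)c1OC | intermediate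
27 | 5-(benzyloxy)-3-methoxy-4-methyl-6-RA-cyclohexa-2,4-dien-1-one (both C6 epimers) | O=C1C=C(OC)C(C)=C(OCc2ccccc2)C1Cc1c(OCc2ccccc2)c(C(=O)[C@H](C)CC)c(OCc2ccccc2)c(C)c1OC | intermediate
28 | 3-(benzyloxy)-5-methoxy-4-methyl-2-RA-phenol | Oc1cc(OC)c(C)c(OCc2ccccc2)c1Cc1c(OCc2ccccc2)c(C(=O)[C@H](C)CC)c(OCc2ccccc2)c(C)c1OC | intermediate
29 | 3-methylbut-2-enoic acid | CC(C)=CC(=O)O | starting material
30 | 3-methylbut-2-enoic trifluoroacetic anhydride | CC(C)=CC(=O)OC(=O)C(F)(F)F | intermediate
31 | 1-[4-(benzyloxy)-2-hydroxy-6-methoxy-5-methyl-3-RA-phenyl]-3-methylbut-2-en-1-one | CC(C)=CC(=O)c1c(O)c(Cc2c(OCc3ccccc3)c(C(=O)[C@H](C)CC)c(OCc3ccccc3)c(C)c2OC)c(OCc2ccccc2)c(C)c1OC | intermediate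
32 | 7-(benzyloxy)-5-methoxy-2,2,6-trimethyl-8-RA-chroman-4-one | CC[C@@H](C)C(=O)c1c(OCc2ccccc2)c(C)c(OC)c(Cc2c(OCc3ccccc3)c(C)c(OC)c3c2OC(C)(C)CC3=O)c1OCc1ccccc1 | intermediate
33 | 5,7-dihydroxy-8-{2,4-dihydroxy-6-methoxy-5-methyl-3-[(2R)-2-methylbutanoyl]benzyl}-2,2,6-trimethylchroman-4-one | CC[C@@H](C)C(=O)c1c(O)c(C)c(OC)c(Cc2c(O)c(C)c(O)c3c2OC(C)(C)CC3=O)c1O | target

## Step count and least certain steps

Total step count: 11. Longest linear sequence: 9 steps (steps 1, 2, 3, 4, 5, 7, 9, 10, 11). The enantiomeric purity should be assayed on 4 and again on 12 and 28.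

**Step 9 (key step).** The 3-benzyloxy group makes 20 a vinylogous ester, which should raise the barrier to ring opening. The most likely failure is therefore slow generation of 24, with polymerisation of the alkyne, ketene dimerisation, or acylation of the product phenol by 24 taking over. The fallback leaves the benzannulation and forms the CH2 bridge last by quinone methide coupling. It sets out from 5, 1 and 29 and rejoins the route at 33.
- A Mannich reaction of 5 with aqueous formaldehyde and dimethylamine at its only free ring carbon gives (2R)-1-{3-[(dimethylamino)methyl]-2,6-dihydroxy-4-methoxy-5-methylphenyl}-2-methylbutan-1-one F1.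
- Separately, 1 and 29 in P2O5/MeSO3H give 5,7-dihydroxy-2,2,6-trimethylchroman-4-one F2, which must be separated from its 8-methyl isomer.
- Heating F1 with F2 in dioxane expels dimethylamine, and the ortho-quinone methide is captured by C8 of F2, its only free ring carbon, to give 33.
- The price is that the ring B regiochemistry then rests on an isomer separation.

**Step 7.** Dimerisation of aldoketene 19 may outrun cycloaddition with the hindered internal ynol ether. The acid chloride 18 may also cyclise onto the ortho benzyloxy oxygen with loss of the benzyl group. The fallback replaces the ketene by a keteniminium ion. It sets out from 12 and returns at 20.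
- Carbodiimide coupling of 12 with dimethylamine gives 3-{2,4-bis(benzyloxy)-6-methoxy-5-methyl-3-[(2R)-2-methylbutanoyl]phenyl}-N,N-dimethylpropanamide F3.
- Activation with Tf2O and 2,4,6-collidine in CH2Cl2 in the presence of 17 gives, by [2+2] cycloaddition with the same polarity-controlled orientation, the cyclobuteniminium triflate N-[3-(benzyloxy)-2-methyl-4-RA-cyclobut-2-en-1-ylidene]-N-methylmethanaminium triflate F4.
- Aqueous NaHCO3 hydrolyses F4 to 20.

**Step 10.** The mixed anhydride may only O-acylate the phenol. The conjugated acylium may react at its tertiary carbon (C-alkylation, then lactonisation to a dihydrocoumarin). The trifluoroacetic acid set free may attack the CH2 bridge or the benzyl ethers. The fallback builds the pyranone without acid. It sets out from 28 and returns at 31 and hence 32.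
- Ortho-formylation with MgCl2, Et3N and paraformaldehyde in MeCN gives 4-(benzyloxy)-2-hydroxy-6-methoxy-5-methyl-3-RA-benzaldehyde F5.
- Nozaki–Hiyama–Kishi addition of 1-bromo-2-methylprop-1-ene (CrCl2, NiCl2 cat., DMF), which is aldehyde-selective and non-basic, gives 1-[4-(benzyloxy)-2-hydroxy-6-methoxy-5-methyl-3-RA-phenyl]-3-methylbut-2-en-1-ol F6.
- MnO2 oxidation gives 31, which closes to 32 with K2CO3 in MeOH.

**Step 11.** The twisted a4 methyl ether, flanked by two ortho substituents, may be cleaved as well. The bridge may suffer acid-induced scission once the phenols are unmasked, or the peri methyl ether may react incompletely at the low temperature needed for selectivity. The fallback separates the two cleavages by mechanism. It sets out from 32 and returns at 33.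
- Hydrogenolysis (H2, palladium on carbon, Pd/C, EtOAc) removes the three benzyl ethers and gives 7-hydroxy-8-{2,4-dihydroxy-6-methoxy-5-methyl-3-[(2R)-2-methylbutanoyl]benzyl}-5-methoxy-2,2,6-trimethylchroman-4-one F7.
- MgI2·OEt2 in toluene/ether at 50 °C then removes only the methyl ether chelated to the C4 carbonyl, giving 33.

**Step 1.** The configuration may erode through ketene formation from 3 or enolisation of the aluminium-bound ketone. The fallback makes the aryl–acyl bond by organometallic addition, in which the ketone exists only after work-up. It sets out from 1 and 2 and returns at 4.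
- 1 is converted with MOMCl and i-Pr2NEt into 1,3,5-tris(methoxymethoxy)-2-methylbenzene F8.
- 2 is converted through 3 and MeNHOMe·HCl/pyridine into (2R)-N-methoxy-N,2-dimethylbutanamide F9.
- Ortho-lithiation of F8 (n-BuLi, THF, 0 °C) between two methoxymethoxy groups and addition to F9 give (2R)-2-methyl-1-[2,4,6-tris(methoxymethoxy)-3-methylphenyl]butan-1-one F10.
- HCl in MeOH removes the acetals to give 4.

## Further compounds

F1 | step 9 | (2R)-1-{3-[(dimethylamino)methyl]-2,6-dihydroxy-4-methoxy-5-methylphenyl}-2-methylbutan-1-one | CC[C@@H](C)C(=O)c1c(O)c(C)c(OC)c(CN(C)C)c1O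
F2 | step 9 | 5,7-dihydroxy-2,2,6-trimethylchroman-4-one | CC1(C)CC(=O)c2c(O)c(C)c(O)cc2O1
F3 | step 7 | 3-{2,4-bis(benzyloxy)-6-methoxy-5-methyl-3-[(2R)-2-methylbutanoyl]phenyl}-N,N-dimethylpropanamide | CN(C)C(=O)CCc1c(OCc2ccccc2)c(C(=O)[C@H](C)CC)c(OCc2ccccc2)c(C)c1OC
F4 | step 7 | N-[3-(benzyloxy)-2-methyl-4-RA-cyclobut-2-en-1-ylidene]-N-methylmethanaminium triflate | C[N+](C)=C1C(Cc2c(OCc3ccccc3)c(C(=O)[C@H](C)CC)c(OCc3ccccc3)c(C)c2OC)C(OCc2ccccc2)=C1C.[O-]S(=O)(=O)C(F)(F)F
F5 | step 10 | 4-(benzyloxy)-2-hydroxy-6-methoxy-5-methyl-3-RA-benzaldehyde | O=Cc1c(O)c(Cc2c(OCc3ccccc3)c(C(=O)[C@H](C)CC)c(OCc3ccccc3)c(C)c2OC)c(OCc2ccccc2)c(C)c1OC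
F6 | step 10 | 1-[4-(benzyloxy)-2-hydroxy-6-methoxy-5-methyl-3-RA-phenyl]-3-methylbut-2-en-1-ol (both carbinol epimers) | CC(C)=CC(O)c1c(O)c(Cc2c(OCc3ccccc3)c(C(=O)[C@H](C)CC)c(OCc3ccccc3)c(C)c2OC)c(OCc2ccccc2)c(C)c1OC
F7 | step 11 | 7-hydroxy-8-{2,4-dihydroxy-6-methoxy-5-methyl-3-[(2R)-2-methylbutanoyl]benzyl}-5-methoxy-2,2,6-trimethylchroman-4-one | CC[C@@H](C)C(=O)c1c(O)c(C)c(OC)c(Cc2c(O)c(C)c(OC)c3c2OC(C)(C)CC3=O)c1O
F8 | step 1 | 1,3,5-tris(methoxymethoxy)-2-methylbenzene | COCOc1cc(OCOC)c(C)c(OCOC)c1
F9 | step 1 | (2R)-N-methoxy-N,2-dimethylbutanamide | CC[C@@H](C)C(=O)N(C)OC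
F10 | step 1 | (2R)-2-methyl-1-[2,4,6-tris(methoxymethoxy)-3-methylphenyl]butan-1-one | CC[C@@H](C)C(=O)c1c(OCOC)c(C)c(OCOC)cc1OCOC
A1 | alternative 1 | 5-[2,4-bis(benzyloxy)-6-methoxy-5-methylphenyl]-1-methoxy-2-methyl-1,3-bis(trimethylsilyloxy)penta-1,3-diene | COC(O[Si](C)(C)C)=C(C)C(O[Si](C)(C)C)=CCc1c(OCc2ccccc2)cc(OCc2ccccc2)c(C)c1OC
A2 | alternative 1 | 5-bromo-2,2-dimethyl-2,3-dihydro-4H-pyran-4-one | CC1(C)CC(=O)C(Br)=CO1
A3 | alternative 1 | 8-[2,4-bis(benzyloxy)-6-methoxy-5-methylbenzyl]-5,7-dihydroxy-2,2,6-trimethylchroman-4-one | COc1c(C)c(OCc2ccccc2)cc(OCc2ccccc2)c1Cc1c(O)c(C)c(O)c2c1OC(C)(C)CC2=O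
A4 | alternative 2 | 5,7-bis(benzyloxy)-8-{3-methoxy-2-[methoxy(trimethylsilyloxy)methylidene]pent-3-en-1-yl}-2,2,6-trimethylchroman-4-one | COC(O[Si](C)(C)C)=C(Cc1c(OCc2ccccc2)c(C)c(OCc2ccccc2)c2c1OC(C)(C)CC2=O)C(OC)=CC
A5 | alternative 2 | (4R)-1-(benzyloxy)-4-methylhex-1-yn-3-one | CC[C@@H](C)C(=O)C#COCc1ccccc1
A6 | alternative 2 | 5,7-bis(benzyloxy)-8-{4-(benzyloxy)-2-hydroxy-6-methoxy-5-methyl-3-[(2R)-2-methylbutanoyl]benzyl}-2,2,6-trimethylchroman-4-one | CC[C@@H](C)C(=O)c1c(OCc2ccccc2)c(C)c(OC)c(Cc2c(OCc3ccccc3)c(C)c(OCc3ccccc3)c3c2OC(C)(C)CC3=O)c1O
A7 | alternative 3 | 3-(benzyloxy)-2-methylcyclobut-2-en-1-one | O=C1CC(OCc2ccccc2)=C1C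
A8 | alternative 3 | 5,7-bis(benzyloxy)-8-(3-methoxyprop-2-yn-1-yl)-2,2,6-trimethylchroman-4-one | COC#CCc1c(OCc2ccccc2)c(C)c(OCc2ccccc2)c2c1OC(C)(C)CC2=O
A9 | alternative 3 | 5,7-bis(benzyloxy)-8-[4-(benzyloxy)-2-hydroxy-6-methoxy-5-methylbenzyl]-2,2,6-trimethylchroman-4-one | Oc1cc(OCc2ccccc2)c(C)c(OC)c1Cc1c(OCc2ccccc2)c(C)c(OCc2ccccc2)c2c1OC(C)(C)CC2=O
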